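**Strategy.** The route rests on cutting both bonds to C8 at once: the C8–O bond to the ether oxygen of ring B (the 2,6-dimethoxy-4-propenylphenoxy ring) and the C7–C8 bond to the carbinol carbon that carries ring A (the trimethoxyphenyl ring). C8 is thus the carbon of an alpha-aryloxy ester nucleophile lying between a phenol O–H and an aldehyde C=O. One co-catalysed three-component reaction of the free phenol, ethyl diazoacetate and 3,4,5-trimethoxybenzaldehyde should forge both bonds and both stereocenters (threo, 7R,8R in the target) without any protecting group; the precursors are the three commercial components themselves. The ester carbon is then taken down to the C9 methyl and C7–OH is acetylated.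

Key step: step 1

Numbering: C7 is the benzylic carbon on ring A, C8 the carbon bearing the oxygen of ring B, C9 the methyl carbon on C8.

Assumption: phenol 1 is bought as the pure E isomer.

Assumption: the sense of induction of the binaphthyl phosphoric acid in step 1 cannot be predicted with confidence; the (R) acid is written, and its equally available mirror image is taken if the first runs show the antipode of the adduct.

**Step 1**
Reactants: 1 2,6-dimethoxy-4-[(E)-prop-1-enyl]phenol; 2 ethyl diazoacetate; 3 3,4,5-trimethoxybenzaldehyde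
Product: 6 ethyl (2S,3R)-2-[2,6-dimethoxy-4-[(E)-prop-1-enyl]phenoxy]-3-hydroxy-3-(3,4,5-trimethoxyphenyl)propanoate, via oxonium ylide 4 (not isolated), via enol 5 (not isolated)
Conditions: Rh2(OAc)4 (2 mol%), (R)-TRIP [(R)-3,3'-bis(2,4,6-triisopropylphenyl)-1,1'-binaphthyl-2,2'-diyl hydrogen phosphate] (10 mol%), 4 Å MS, CH2Cl2, 0 °C; 2 (1.2 equiv) added over 2 h to 1 and 3 (1.5 equiv)
Reagents that add atoms: none
Why: Proposed new method: Rh2(OAc)4 decomposes 2 to an electrophilic rhodium carbene, the hydroxyl oxygen of 1 adds to it (C8–O bond) to give oxonium ylide 4, proton transfer to the carbonyl oxygen turns 4 into enol 5, and 5 adds to aldehyde 3 (C7–C8 bond) while the phosphoric acid binds the enol O–H through its P=O oxygen and the aldehyde oxygen through its P–OH in a cyclic hydrogen-bonded transition state. The closest known reaction type is the Rh2(OAc)4/chiral acid co-catalysed three-component trapping of alcohol-derived oxonium ylides of aryldiazoacetates with imines (Mannich type) or with Lewis-acid-activated aldehydes (aldol type); a phenol, an acceptor-only diazoacetate and a neutral aryl aldehyde have not been combined in this way. No ring is closed. C7 and C8 are set together in the acid-bound transition state: the relative threo (2,3-syn) configuration by the enol geometry and the placement of ring A away from the 3,3'-aryl walls of the acid, the absolute 2S,3R configuration by the axial chirality of the binaphthyl acid. The step needs O–H capture ahead of cyclopropanation, trapping ahead of the plain proton shift, threo over erythro and one enantioface; in the substrate the hydroxyl is the most nucleophilic site, ring positions 2, 4 and 6 of the phenol are blocked, the propenyl group is 1,2-disubstituted and so a slow cyclopropanation partner, the ortho methoxy oxygens can hold the ylide or enol proton and lengthen its lifetime, and 3 has no alpha hydrogen and is present in excess while 2 is kept at low concentration.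

**Step 2**
Reactants: 6 ethyl (2S,3R)-2-[2,6-dimethoxy-4-[(E)-prop-1-enyl]phenoxy]-3-hydroxy-3-(3,4,5-trimethoxyphenyl)propanoate
Product: 7 (1R,2R)-2-[2,6-dimethoxy-4-[(E)-prop-1-enyl]phenoxy]-1-(3,4,5-trimethoxyphenyl)propane-1,3-diol
Conditions: LiBH4, THF, 0 °C to rt; then aq NH4Cl
Reagents that add atoms: none
Why: Borohydride reduction of an ester activated by its alpha-aryloxy group (LiBH4 ester reduction) should give the 1,3-diol without touching the styrenyl double bond or either stereocenter; the C8 descriptor changes from S to R only because CH2OH ranks below C7 whereas CO2Et ranked above it.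

**Step 3**
Reactants: 7 (1R,2R)-2-[2,6-dimethoxy-4-[(E)-prop-1-enyl]phenoxy]-1-(3,4,5-trimethoxyphenyl)propane-1,3-diol
Product: 8 (2R,3R)-2-[2,6-dimethoxy-4-[(E)-prop-1-enyl]phenoxy]-3-hydroxy-3-(3,4,5-trimethoxyphenyl)propyl 4-methylbenzenesulfonate
Conditions: TsCl (1.1 equiv), pyridine, CH2Cl2, 0 °C
Reagents that add atoms: p-toluenesulfonyl chloride, Cc1ccc(cc1)S(=O)(=O)Cl
Why: Selective tosylation: with a small excess of TsCl at 0 °C the unhindered primary hydroxyl at C9 should react well ahead of the secondary benzylic hydroxyl, which is flanked by ring A and the aryloxy-bearing C8; no stereocenter is touched.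

**Step 4**
Reactants: 8 (2R,3R)-2-[2,6-dimethoxy-4-[(E)-prop-1-enyl]phenoxy]-3-hydroxy-3-(3,4,5-trimethoxyphenyl)propyl 4-methylbenzenesulfonate
Product: 9 (1R,2R)-2-[2,6-dimethoxy-4-[(E)-prop-1-enyl]phenoxy]-1-(3,4,5-trimethoxyphenyl)propan-1-ol
Conditions: LiEt3BH (4 equiv), THF, 0 °C to rt; then H2O
Reagents that add atoms: none
Why: Hydride SN2 displacement of a primary sulfonate by LiEt3BH (reductive removal of the tosyloxy group) should turn C9 into the methyl group; C7 and C8 are not reaction centers, the aryl methyl ethers and the propenyl group are inert at this temperature, and the C7 alkoxide is reprotonated on work-up.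

**Step 5**
Reactants: 9 (1R,2R)-2-[2,6-dimethoxy-4-[(E)-prop-1-enyl]phenoxy]-1-(3,4,5-trimethoxyphenyl)propan-1-ol
Product: 10 [(1R,2R)-2-[2,6-dimethoxy-4-[(E)-prop-1-enyl]phenoxy]-1-(3,4,5-trimethoxyphenyl)propyl] acetate
Conditions: Ac2O, pyridine, DMAP (cat.), CH2Cl2, rt
Reagents that add atoms: acetic anhydride, CC(=O)OC(C)=O
Why: DMAP-catalysed acetylation of the secondary benzylic alcohol with Ac2O (nucleophilic acyl transfer) acylates oxygen without breaking the C7–O bond, so the 7R,8R configuration is retained.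

**Compound list**
1 | 2,6-dimethoxy-4-[(E)-prop-1-enyl]phenol | C/C=C/c1cc(OC)c(O)c(OC)c1 | starting material
2 | ethyl diazoacetate | CCOC(=O)C=[N+]=[N-] | starting material
3 | 3,4,5-trimethoxybenzaldehyde | COc1cc(C=O)cc(OC)c1OC | starting material
4 | oxonium ylide: the phenol oxygen of 1, still carrying its hydrogen, bonded to the carbanionic CH of an ethoxycarbonylmethyl unit | C/C=C/c1cc(OC)c([OH+][CH-]C(=O)OCC)c(OC)c1 | intermediate
5 | (E)-1-ethoxy-2-[2,6-dimethoxy-4-[(E)-prop-1-enyl]phenoxy]ethen-1-ol (ester enol, OH cis to the aryloxy oxygen) | C/C=C/c1cc(OC)c(O/C=C(/OCC)O)c(OC)c1 | intermediate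
6 | ethyl (2S,3R)-2-[2,6-dimethoxy-4-[(E)-prop-1-enyl]phenoxy]-3-hydroxy-3-(3,4,5-trimethoxyphenyl)propanoate | C/C=C/c1cc(OC)c(O[C@H](C(=O)OCC)[C@H](O)c2cc(OC)c(OC)c(OC)c2)c(OC)c1 | intermediate
7 | (1R,2R)-2-[2,6-dimethoxy-4-[(E)-prop-1-enyl]phenoxy]-1-(3,4,5-trimethoxyphenyl)propane-1,3-diol | C/C=C/c1cc(OC)c(O[C@H](CO)[C@H](O)c2cc(OC)c(OC)c(OC)c2)c(OC)c1 | intermediate
8 | (2R,3R)-2-[2,6-dimethoxy-4-[(E)-prop-1-enyl]phenoxy]-3-hydroxy-3-(3,4,5-trimethoxyphenyl)propyl 4-methylbenzenesulfonate | C/C=C/c1cc(OC)c(O[C@H](COS(=O)(=O)c2ccc(C)cc2)[C@H](O)c2cc(OC)c(OC)c(OC)c2)c(OC)c1 | intermediate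
9 | (1R,2R)-2-[2,6-dimethoxy-4-[(E)-prop-1-enyl]phenoxy]-1-(3,4,5-trimethoxyphenyl)propan-1-ol | C/C=C/c1cc(OC)c(O[C@H](C)[C@H](O)c2cc(OC)c(OC)c(OC)c2)c(OC)c1 | intermediate
10 | [(1R,2R)-2-[2,6-dimethoxy-4-[(E)-prop-1-enyl]phenoxy]-1-(3,4,5-trimethoxyphenyl)propyl] acetate | C/C=C/c1cc(OC)c(O[C@H](C)[C@H](OC(C)=O)c2cc(OC)c(OC)c(OC)c2)c(OC)c1 | target

Total step count: 5. Longest linear sequence: 5 steps (1 to 6, 7, 8, 9, 10).

**Steps most likely to fail**

Step 1. Process at risk: the enol may tautomerise to the plain O–H insertion ester before the aldehyde reaches it, the carbene may add to the propenyl double bond or to the aldehyde oxygen, and the acid may give poor threo or facial control. The fallback uses known auxiliary chemistry, sets out from 1 and comes back at 7.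
- Williamson alkylation of 1 with bromoacetic acid (NaOH, H2O, 80 °C) gives 2-[2,6-dimethoxy-4-[(E)-prop-1-enyl]phenoxy]acetic acid F1.
- Pivaloyl chloride and Et3N (THF, −20 °C) convert it into 2-[2,6-dimethoxy-4-[(E)-prop-1-enyl]phenoxy]acetic pivalic anhydride F2, which is not isolated.
- F2 acylates (S)-4-benzyloxazolidin-2-one deprotonated with n-BuLi (−78 °C) to give (4S)-4-benzyl-3-[2-[2,6-dimethoxy-4-[(E)-prop-1-enyl]phenoxy]acetyl]-1,3-oxazolidin-2-one F3.
- Enolisation of F3 with Bu2BOTf and iPr2NEt (CH2Cl2, −78 °C) and addition of 3 (Evans syn aldol) should give (4S)-4-benzyl-3-[(2S,3R)-2-[2,6-dimethoxy-4-[(E)-prop-1-enyl]phenoxy]-3-hydroxy-3-(3,4,5-trimethoxyphenyl)propanoyl]-1,3-oxazolidin-2-one F4. This is the syn (threo) adduct, and its two new centers are fixed by the benzyl group of the auxiliary.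
- LiBH4 (THF, 1 equiv H2O, 0 °C) then removes the auxiliary reductively and gives 7 directly, after which steps 3 to 5 run as written.

Step 4. Process at risk: hydride substitution at C9 is slowed by the oxygen on C8, so the lithium alkoxide formed at C7 may act first (oxetane closure or fragmentation of the C7–C8 bond), or hydride may attack sulfur and return the diol. The fallback sets out from 8 and comes back at 9.
- C7–OH is capped with TBSOTf and 2,6-lutidine (CH2Cl2, −78 to 0 °C) to give (2R,3R)-3-[tert-butyl(dimethyl)silyl]oxy-2-[2,6-dimethoxy-4-[(E)-prop-1-enyl]phenoxy]-3-(3,4,5-trimethoxyphenyl)propyl 4-methylbenzenesulfonate F5.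
- With no alkoxide present, LiEt3BH (THF, rt) reduces the tosylate to tert-butyl-[(1R,2R)-2-[2,6-dimethoxy-4-[(E)-prop-1-enyl]phenoxy]-1-(3,4,5-trimethoxyphenyl)propoxy]-dimethylsilane F6.
- TBAF (THF, 0 °C) frees 9.

Step 3. Process at risk: sulfonylation may not stop at the primary hydroxyl, or the primary tosylate may cyclise or be displaced by chloride on standing. The fallback sets out from 7 and comes back at 9.
- Garegg–Samuelsson iodination (I2, PPh3, imidazole, CH2Cl2, 0 °C), which activates only the unhindered primary hydroxyl, gives (1R,2S)-2-[2,6-dimethoxy-4-[(E)-prop-1-enyl]phenoxy]-3-iodo-1-(3,4,5-trimethoxyphenyl)propan-1-ol F7. The spatial arrangement is unchanged; the C8 descriptor changes because CH2I outranks C7.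
- LiEt3BH (THF, 0 °C) reduces the iodide to 9.

**Further compounds**
F1 | step 1 | 2-[2,6-dimethoxy-4-[(E)-prop-1-enyl]phenoxy]acetic acid | C/C=C/c1cc(OC)c(OCC(=O)O)c(OC)c1
F2 | step 1 | 2-[2,6-dimethoxy-4-[(E)-prop-1-enyl]phenoxy]acetic pivalic anhydride | C/C=C/c1cc(OC)c(OCC(=O)OC(=O)C(C)(C)C)c(OC)c1
F3 | step 1 | (4S)-4-benzyl-3-[2-[2,6-dimethoxy-4-[(E)-prop-1-enyl]phenoxy]acetyl]-1,3-oxazolidin-2-one | C/C=C/c1cc(OC)c(OCC(=O)N2[C@@H](Cc3ccccc3)COC2=O)c(OC)c1
F4 | step 1 | (4S)-4-benzyl-3-[(2S,3R)-2-[2,6-dimethoxy-4-[(E)-prop-1-enyl]phenoxy]-3-hydroxy-3-(3,4,5-trimethoxyphenyl)propanoyl]-1,3-oxazolidin-2-one | C/C=C/c1cc(OC)c(O[C@H](C(=O)N2[C@@H](Cc3ccccc3)COC2=O)[C@H](O)c2cc(OC)c(OC)c(OC)c2)c(OC)c1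
F5 | step 4 | (2R,3R)-3-[tert-butyl(dimethyl)silyl]oxy-2-[2,6-dimethoxy-4-[(E)-prop-1-enyl]phenoxy]-3-(3,4,5-trimethoxyphenyl)propyl 4-methylbenzenesulfonate | C/C=C/c1cc(OC)c(O[C@H](COS(=O)(=O)c2ccc(C)cc2)[C@H](O[Si](C)(C)C(C)(C)C)c2cc(OC)c(OC)c(OC)c2)c(OC)c1
F6 | step 4 | tert-butyl-[(1R,2R)-2-[2,6-dimethoxy-4-[(E)-prop-1-enyl]phenoxy]-1-(3,4,5-trimethoxyphenyl)propoxy]-dimethylsilane | C/C=C/c1cc(OC)c(O[C@H](C)[C@H](O[Si](C)(C)C(C)(C)C)c2cc(OC)c(OC)c(OC)c2)c(OC)c1
F7 | step 3 | (1R,2S)-2-[2,6-dimethoxy-4-[(E)-prop-1-enyl]phenoxy]-3-iodo-1-(3,4,5-trimethoxyphenyl)propan-1-ol | C/C=C/c1cc(OC)c(O[C@H](CI)[C@H](O)c2cc(OC)c(OC)c(OC)c2)c(OC)c1
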